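The runs were generated by integration from invented constants; the scatter is artificial.

The vessel holds two phases, E in the first and D in the second, and you want its contents at 4.0 min.

| flask | E | D | remark | time | volume of the second phase over the first |
|---|---|---|---|---|---|
| maple | 0.050 M | 0.95 equiv | run made earlier |  |  |
| ash | 0.20 M | 0.95 equiv | run made earlier |  |  |
| larch | 0.10 M | 1.4 equiv | run made earlier |  |  |
| flask | 0.10 M | 0.950 equiv |  | 4.0 min | 1.0 |

| run | time / min | G / % | Q / % |
|---|---|---|---|
| maple | 0.833 | 1.1 | 0.3 |
| maple | 1.50 | 3.5 | 0.6 |
| maple | 2.50 | 6.8 | 0.5 |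
| maple | 3.00 | 8.8 | 0.9 |
| maple | 4.00 | 11.9 | 1.0 |
| maple | 5.00 | 14.7 | 1.3 |
| ash | 0.417 | 1.0 | 0.2 |
| ash | 0.667 | 3.6 | 0.3 |
| ash | 1.00 | 6.5 | 1.1 |
| ash | 2.00 | 14.1 | 3.0 |
| ash | 3.00 | 20.5 | 3.6 |
| ash | 5.00 | 30.1 | 3.8 |
| larch | 1.00 | 5.0 | 0.7 |
| larch | 2.00 | 13.2 | 2.0 |
| larch | 3.00 | 20.7 | 3.8 |
| larch | 4.00 | 26.2 | 4.1 |
| larch | 5.00 | 30.9 | 4.7 |

(readings scatter by 0.3 percentage points)

- amount of G and J and Q together at 4.0 min, in percent of the E charged
- part of the E charged that has reacted at 4.0 min

- what is said of G includes J and Q
- in the second phase: D, J; everything else is in the first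
- charges count per volume of the first phase; a concentration in a rate is the amount of a species over the volume of its own phase; every rate counts per litre of the first phase
- what was read earlier has a scatter of 0.3 percentage points, one standard deviation
- the earlier runs hold the two phases in the same ratio of volumes as the flask asked about
- what has gone from E into another species counts as reacted, even if it can come back

1. The G column already counts J and Q, so a G reading is y. Up to a fixed time, the mean slope of a run is its reading over that time, so mean slopes compare as readings do.

2. At 4.00 min maple reads 11.9%. The ash run, taken as a straight chord between 3.00 min and 5.00 min, gives 25.3%. Their ratio gives 0.544, the mean-slope order (an apparent order): the power of the E charge by which the mean slope grows at fixed equivalents of D.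

3. First way: maple's reading, scaled to 0.10 M of E with this power, gives 17.4% for the flask.

4. Second way: larch has the flask's E but more D. Taking y as proportional to D, which is my assumption, its 26.2% becomes 17.8%. The two ways use different runs and part by 0.40 percentage points, so I commit to 17.6%.

5. The chord is the suspect. The pair at 5.00 min needs none and gives an order of 0.517, which moves the first way by 0.32 points, against a scatter of 0.3 points.

6. No run reads E, so for cv I hold y as a floor and give no value.

The forecast says y 18% and cv 18%, on the ground that “everything that has left E is in this total, so cv equals y”.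

The flask gives y 18.8% and cv 47.7%.

    E + L → G (k = 5.80 M⁻¹ min⁻¹)
    L ⇌ D, rate k2*([L] - [D]/K2) per volume of the first phase (partition coefficient = 1.70, kL = 0.420 min⁻¹)
    L + G ⇌ Q, settled at all times (K = 10.0 M⁻¹)
    G ⇌ J, rate k4*([G] - [J]/K4) per volume of the first phase (partition coefficient = 1.30, kL = 0.280 min⁻¹)
    E ⇌ Z (K = 0.450, k = 0.330 min⁻¹)
    G → X (k = 0.140 min⁻¹)

My first way falls 1.4 points short of y, while cv stands 29 points above y, and at 4.00 min the flask holds Z 25.4% and X 3.47%. In the flask at 1.28 min, the forward step to Z alone uses E 3.8 times as fast as the step to G. For the neighbour with 0.040 M of E, the same order scales maple to 10.5%, and that neighbour gives y 10.2%. Its Z stands at 27.9% and its cv at 39.9%.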